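The numbers in the tables are simulated from invented constants.

I was to read the flask at 5.0 min, so the first thing I wanted to know was what it could still pay for by then.

in all of them: starting complex 0.082 M; incoming ligand 0.123 M

| run | scavenger | remark | time |
|---|---|---|---|
| birch | 0.18 M | run made earlier |  |
| flask | 0.123 M |  | 5.0 min |

birch run (percent of the starting complex charged)

| time / s | starting complex / % | complex with one exchanged / % |
|---|---|---|
| 15.0 | 53.1 | 42.8 |
| 30.0 | 33.3 | 54.1 |
| 50.0 | 22.8 | 60.6 |
| 60.0 | 18.1 | 58.5 |

(scatter of a reading: 1 percentage point)

- amounts and yields of leaving ligand count idle adduct too
- the numbers in the tables scatter with a standard deviation of 1 percentage point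
- on the list of suspects stand: starting complex + incoming ligand -> leaving ligand + complex with one exchanged; complex with one exchanged + incoming ligand -> leaving ligand + complex with two exchanged; complex with two exchanged + incoming ligand -> leaving ligand + complex with three exchanged; complex with three exchanged + incoming ligand -> leaving ligand + complex with four exchanged; leaving ligand + incoming ligand <-> idle adduct; scavenger + leaving ligand -> scavenged by-product
- the earlier runs do not show how much of incoming ligand is bound; that part of a forecast is a guess
- no earlier run changes the charge of scavenger; that part of a forecast is a guess

1. part of the starting complex that has reacted at 5.0 min
2. share of the unused incoming ligand that is free and not bound as idle adduct, at 5.0 min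

Each exchange costs one incoming ligand, so I kept a ledger. The budget, 1.50 here, is the incoming ligand available per starting complex charged. The bench rule says that a budget above one finishes the starting complex. The birch run had the same two charges, so I tested the rule on its last reading, at 60.0 s. Counting one exchange for each complex with one exchanged and at least two for the remainder, that run had spent, on its scattered readings, about 1.05 or more per complex charged, which left about 0.447 or less. Yet 18.1% starting complex and 58.5% complex with one exchanged could both still take ligand. In the birch run the ligand left per complex of those two kinds was about 0.584, below one, so it did not cover one more exchange on each, and there the rule stopped working. I therefore expected this flask, with the same budget, to spend its incoming ligand, the limiting reagent, with some starting complex unreacted, though the ledger gave me no figure for how much.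

The forecast put 94% reacted and 75% of the unused incoming ligand free, calling the second “a guess, probably mostly free”.

The flask gave 90.0% reacted and 99.7% free, so the forecast held on the first and stood 25 percentage points low on the second.

    starting complex + incoming ligand → leaving ligand + complex with one exchanged (k = 0.430 M⁻¹ s⁻¹)
    complex with one exchanged + incoming ligand → leaving ligand + complex with two exchanged (k = 0.130 M⁻¹ s⁻¹)
    complex with two exchanged + incoming ligand → leaving ligand + complex with three exchanged (k = 0.710 M⁻¹ s⁻¹)
    complex with three exchanged + incoming ligand → leaving ligand + complex with four exchanged (k = 0.100 M⁻¹ s⁻¹)
    leaving ligand + incoming ligand ⇌ idle adduct, settled at all times (K = 11.0 M⁻¹)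
    scavenger + leaving ligand → scavenged by-product (k = 46.0 M⁻¹ s⁻¹)

A neighbour flask with 0.049 M incoming ligand had a budget of 0.598 and reacted 51.8% of its starting complex, under that budget. At 5.00 min this flask kept 0.37% of its incoming ligand, a remaining budget of 0.555% per starting complex charged. Ten times the time, 50.0 min, took starting complex from 9.96% to 9.85%, inside that remainder, and left the part reacted at 90.2%.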